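**Assumption:** the target has no stereocentre (it is achiral), so no stereocontrol is needed; compound 3 is formed racemic and its stereocentre is erased in step 2.

## Retrosynthetic overview

1. The only C–C bond outside the ring is aryl–CH2OH. It is the key bond and is made from 3-bromophenol (1) and glyoxylic acid (2) by an intermolecular aldol-type addition of the phenolate (a vinylogous enolate) through its para carbon, giving mandelic acid 3.
2. The surplus carboxyl carbon of 3 is removed by oxidative decarboxylation to give aldehyde 4.
3. The two bromines ortho to OH are introduced on 4 (through 5) to give 6; the bromine meta to OH comes from 1.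
4. Reduction of the formyl group of 6 gives the target 7. This is done last because 4-hydroxybenzyl alcohols are labile (quinone methide formation) and would suffer ipso-substitution under bromination.
5. No ring is formed; the benzene ring is carried through from 1.

## Route

Step 1
Reactants: 1 3-bromophenol; 2 glyoxylic acid (50 wt% aqueous solution)
Product: 3 rac-2-(2-bromo-4-hydroxyphenyl)-2-hydroxyacetic acid (2-bromo-4-hydroxymandelic acid)
Conditions: 1 (1.5 equiv), 2 (1.0 equiv), NaOH (2.6 equiv), H2O, 0 → 30 °C, 24 h; HCl to pH 7, toluene wash (recovers excess 1); HCl to pH 1, EtOAc extraction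
Reagents that add atoms: none
Why: The phenolate of 1 adds through its para carbon to the aldehyde of glyoxylate (aldol-type hydroxyalkylation, the hydroxymandelic acid condensation); para attack is favoured in aqueous NaOH, the carboxylate of the adduct suppresses a second arylation, and the new benzylic stereocentre is formed racemic and removed in step 2.

Step 2
Reactants: 3 rac-2-(2-bromo-4-hydroxyphenyl)-2-hydroxyacetic acid
Product: 4 2-bromo-4-hydroxybenzaldehyde
Conditions: FeCl3·6H2O (2.4 equiv), H2O/toluene, 85 °C, 2 h; chromatography or crystallisation
Reagents that add atoms: none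
Why: Trivalent iron oxidises the 4-hydroxymandelic acid in two one-electron steps with loss of CO2, and the resulting quinone methide enol tautomerises to the 4-hydroxybenzaldehyde (oxidative decarboxylation); any ortho isomer from step 1 ends as the far less polar, chelated 4-bromosalicylaldehyde and is removed here.

Step 3
Reactants: 4 2-bromo-4-hydroxybenzaldehyde
Product: 6 2,3,5-tribromo-4-hydroxybenzaldehyde, via 2,5-dibromo-4-hydroxybenzaldehyde 5 (not isolated)
Conditions: Br2 (2.15 equiv), NaOAc (2.5 equiv), AcOH, rt → 45 °C, 4 h; aq. NaHSO3 quench
Reagents that add atoms: bromine, BrBr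
Why: Electrophilic aromatic bromination: OH directs to its two free ortho positions (also meta to CHO) while the para position is occupied; the first bromine enters at the less hindered C5 (5), the second at C3, and buffered, limited Br2 avoids ipso-bromodeformylation.

Step 4
Reactants: 6 2,3,5-tribromo-4-hydroxybenzaldehyde
Product: 7 2,3,6-tribromo-4-(hydroxymethyl)phenol
Conditions: NaBH4 (1.5 equiv), THF/H2O (4:1), 0 °C, 1 h; aq. NH4Cl to pH 6, EtOAc, concentrate below 30 °C
Reagents that add atoms: none
Why: Borohydride reduction of the aldehyde (hydride addition) leaves aryl bromides untouched and creates no stereocentre; an alcohol-free solvent and a cold, near-neutral work-up prevent quinone methide formation and ether artefacts.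

## Compound list

1 | 3-bromophenol | Oc1cccc(Br)c1 | starting material
2 | glyoxylic acid (oxoacetic acid) | O=CC(=O)O | starting material
3 | rac-2-(2-bromo-4-hydroxyphenyl)-2-hydroxyacetic acid | OC(C(=O)O)c1ccc(O)cc1Br | intermediate
4 | 2-bromo-4-hydroxybenzaldehyde | O=Cc1ccc(O)cc1Br | intermediate
5 | 2,5-dibromo-4-hydroxybenzaldehyde | O=Cc1cc(Br)c(O)cc1Br | intermediate (not isolated)
6 | 2,3,5-tribromo-4-hydroxybenzaldehyde | O=Cc1cc(Br)c(O)c(Br)c1Br | intermediate
7 | 2,3,6-tribromo-4-(hydroxymethyl)phenol | OCc1cc(Br)c(O)c(Br)c1Br | target

## Summary

Total step count: 4. Longest linear sequence: 4 steps (1 → 3 → 4 → 6 → 7).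

Steps most likely to fail, each with a fallback:

**Step 1 (para/ortho selectivity and isolation of the water-soluble acid).** The fallback fixes the regiochemistry by blocking both ortho positions first. It sets out from compound 1. Ortho-selective dibromination (Br2 2.0 equiv, t-BuNH2, toluene, −70 °C → rt) gives 2,3,6-tribromophenol F1, whose only free activated position is para to OH. Aldol-type addition of its phenolate to 2 (NaOH, H2O, 50 °C; slower because the phenolate is less nucleophilic) gives rac-2-hydroxy-2-(2,3,5-tribromo-4-hydroxyphenyl)acetic acid F2. Oxidative decarboxylation with FeCl3·6H2O as in step 2 then gives aldehyde 6, where the fallback comes back to the route; steps 2 and 3 are bypassed.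

**Step 2 (over-oxidation or phenol coupling under trivalent iron).** The fallback removes the extra carbon by glycol cleavage instead. It sets out from compound 3. Carboxylate-selective methylation (MeI, KHCO3, DMF, rt) gives methyl rac-2-(2-bromo-4-hydroxyphenyl)-2-hydroxyacetate F3. NaBH4 (EtOH/THF, 0 °C → rt; α-hydroxy esters are reduced readily) gives rac-1-(2-bromo-4-hydroxyphenyl)ethane-1,2-diol F4. NaIO4 (THF/H2O, 0 °C) cleaves the 1,2-diol to the aldehyde, coming back to the route at compound 4.

**Step 3 (hindered second bromination at C3, or ipso-bromodeformylation).** The fallback brominates at the ester oxidation level, where the para carbon cannot be displaced. It sets out from compound 4. Pinnick oxidation (NaClO2, NaH2PO4, 2-methyl-2-butene, t-BuOH/H2O) gives 2-bromo-4-hydroxybenzoic acid F5. Fischer esterification (MeOH, cat. H2SO4, reflux) gives methyl 2-bromo-4-hydroxybenzoate F6. Bromination (Br2, NaOAc, AcOH, 45 °C) gives methyl 2,3,5-tribromo-4-hydroxybenzoate F7. Reduction with i-Bu2AlH (4 equiv, THF, −78 → 0 °C; inert to aryl bromides) gives the benzylic alcohol, coming back to the route at compound 7; step 4 is bypassed.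

## Further compounds

F1 | step 1 | 2,3,6-tribromophenol | Oc1c(Br)ccc(Br)c1Br
F2 | step 1 | rac-2-hydroxy-2-(2,3,5-tribromo-4-hydroxyphenyl)acetic acid | OC(C(=O)O)c1cc(Br)c(O)c(Br)c1Br
F3 | step 2 | methyl rac-2-(2-bromo-4-hydroxyphenyl)-2-hydroxyacetate | COC(=O)C(O)c1ccc(O)cc1Br
F4 | step 2 | rac-1-(2-bromo-4-hydroxyphenyl)ethane-1,2-diol | OCC(O)c1ccc(O)cc1Br
F5 | step 3 | 2-bromo-4-hydroxybenzoic acid | OC(=O)c1ccc(O)cc1Br
F6 | step 3 | methyl 2-bromo-4-hydroxybenzoate | COC(=O)c1ccc(O)cc1Br
F7 | step 3 | methyl 2,3,5-tribromo-4-hydroxybenzoate | COC(=O)c1cc(Br)c(O)c(Br)c1Br
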